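(The rate constants are invented; no experiment stands behind them.)

49.1% of the substrate charged: with that figure the kineticist opened the meeting on grey, the flask at 50 °C. She called it the ceiling yield Y*, the product that the second catalyst delivers in the time of the run if all of it stands as catalyst intermediate and the coupling partner stays at its charge. In symbols, Y* is the loading of second catalyst times kc, the rate constant of the coupling step, times cB, the charged coupling partner, times the time.

in all of them: substrate 0.78 M; coupling partner 1.05 equiv; free catalyst 20 mol%; second catalyst 0.5 mol%; time 12 s

|  | temperature | remark |
|---|---|---|
| blue | −10 °C |  |
| grey | 50 °C |  |
| amber | 20 °C |  |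
| ochre |  | at −10 °C until 6.0 s, from then on at 50 °C |

- the flask that comes out highest in amount of product, in percent of the substrate charged, or "all alike" when all lie within 1.5 percentage points (blue / grey / amber / ochre / all alike)
- product at the end, in percent of the substrate charged, blue
- product at the end, in percent of the substrate charged, grey
- product at the end, in percent of the substrate charged, amber
- product at the end, in percent of the substrate charged, ochre

- the list of constants is for 50 °C, to be carried to other temperatures by the activation energies and enthalpies

    substrate + free catalyst → free catalyst + open intermediate (k1 = 1.4 M⁻¹ s⁻¹, Ea1 = 56.0 kJ mol⁻¹)
    second catalyst + open intermediate ⇌ catalyst intermediate (K2 = 460 M⁻¹, k2 = 52 M⁻¹ s⁻¹, Ea2 = 38.0 kJ mol⁻¹, ΔH2 = −20.0 kJ mol⁻¹)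
    coupling partner + catalyst intermediate → second catalyst + product (k3 = 10 M⁻¹ s⁻¹, Ea3 = 49.0 kJ mol⁻¹)
    (constants at 50 °C)

The process chemist recalled the sequence: free catalyst opens the substrate to the open intermediate, second catalyst binds that reversibly as catalyst intermediate, and coupling partner releases product and second catalyst. He asked whether the ceiling is reached at all. The kineticist turned the constants into times at the charged amounts. In grey the feed is pseudo-first-order, since free catalyst returns, with a time of 4.58 s, and at the start it supplies 5.33 times the flux of the ceiling, so open intermediate must pile up.

She then set capture against release, dropping the reverse step because it is slow. Capture equals release when open intermediate stands at 20.2% of the substrate charged, a Michaelis-type constant. With 92.7% of the substrate fed by the end, the share of second catalyst held as catalyst intermediate, its resting state, gives 40.4%.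

The process chemist objected that coupling partner falls as product forms. Taking its mean over the run, I, keeping these minutes, commit to 32.6% for grey, which ignores the early lag and so stands high. For ochre the meeting wrote a ceiling of 24.6% from the hot stretch. For blue it wrote 0.768%, with the coupling step slower by a factor of 64. The ceiling of grey therefore stands above those of ochre and blue, and amber was left unreckoned.

The forecast named grey and gave 0.04% for blue, 29.5% for grey, 3.3% for amber and 14.4% for ochre, holding that at the lower temperatures “all the rate constants fall steeply”.

The simulation gives 0.0366% for blue, 29.4% for grey, 3.15% for amber and 14.1% for ochre, so grey is highest, and my grey figure stands 3.2 percentage points above its result.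

Grey reached 59.9% of its ceiling, with catalyst intermediate at 80.9% of the second catalyst at the end. Blue reached 4.77% of its ceiling. Its neighbour, blue with 2.60 equiv of coupling partner, has a ceiling of 1.90%, larger by a factor of 2.48. That flask gave 0.0620%, which is 3.26% of its ceiling, and the factor of 1.69 by which its product exceeds that of blue is smaller than the factor on the ceiling. Its catalyst intermediate stood at 7.65% of the second catalyst at the end, against 12.3% in blue.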